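## The problem

Compound 33 is a resveratrol trimer made of two 2,3-diaryl-2,3-dihydrobenzofurans. The unprimed unit (benzo ring A) carries an (E)-4-hydroxystyryl group on C4 and is bonded through C3 to C6' of ring B of the primed unit. It has four stereocentres, C2 (S), C3 (S), C2' (R) and C3' (R), trans within each furan ring. Inside one ring the two centres can control each other: the C2 aryl group shields one face of C3, and a C2–O bond para to an oxygenated aryl group can equilibrate to trans. The two rings are separated by ring B and have opposite sense, so two independent sources of absolute configuration are needed. The linking bond joins an sp3 carbon to a ring position meta to both oxygens of ring B, so Friedel–Crafts chemistry (which would go to C5' or C7') is ruled out and a cross-coupling is required. Seven phenols, the E-stilbene (light, oxidants, hydrogenation, acid) and the benzylic C2–O and C2'–O bonds para to hydroxyl (ionisation in acid, quinone methide formation in hot base) will not survive rough treatment, so the phenols stay masked until a short, cold end game. The enabling feature is that O1, C2 with its 4-hydroxyphenyl group, C3 and ring A with its 1,3,5-pattern (O1 on C7a, hydroxyl on C6, carbon on C4) are the atoms of (2S)-naringenin 1. Its C2 is already S, its chelated hydroxyl sits where the styryl group belongs, and its only surplus is the carbonyl carbon between C3 and ring A, which a 1,2-shift of ring A can push out of the ring and leave on C3 as a carboxyl handle where the bond to ring B must be made.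

## Retrosynthesis

Benzofuran numbering is used for the dihydrobenzofurans and flavanone numbering for the chromanones.

**Unmasking.** Target 33 is traced to bis-phenol 32 and then to the fully masked trimer 31 (five methyl ethers, two aryl mesylates). No skeletal bond is cut. Methyl ethers are chosen because they survive trivalent iodine, base, zinc and nickel. Mesylates are chosen because the C2 and C2' aryl groups must be electron-poor during the ring contractions. The forward steps are a cold mesylate cleavage and one global demethylation.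

**C3–C6' bond.** Trimer 31 is cut into redox-active ester 14 and aryl iodide 30. This cut halves the molecule into two dihydrobenzofurans of similar size, each with one pair of stereocentres. It is also the only cut that places the aryl group on the meta position of ring B without relying on aromatic substitution. The forward reaction is a nickel-catalysed decarboxylative cross-electrophile coupling. The C3 radical must be captured anti to the C2 aryl group, so the final C3 configuration is set here and the ester stereocentre made earlier is only provisional.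

**Handle and styryl group.** Ester 14 comes from acid 12, which comes from methyl ester 11, which comes from triflate 9 and styrylboronate 10 by cutting C4–C(alkene). The alkene cannot be carried through an oxidation with trivalent iodine, so it enters after the key step. It enters before the nickel step so that no aryl triflate competes with the iodide. The triflate is already in place because it is the chelated hydroxyl of 1.

**Key disconnection.** Ester 9 is unfolded to flavanone 4: the C3–C3a bond is cut and the ring A carbon is reattached to the ester carbon, which becomes the ketone. Other routes to trans-2-aryl-2,3-dihydrobenzofuran-3-carboxylates (carbene C–H insertion, quinone methide annulation) need an asymmetric catalyst and a separately built ring A. This cut reaches a natural product that already has C2, the aryl group and the whole oxygenation pattern. The forward reaction must make ring A migrate, and not the C2 aryl group, and must leave C2 alone.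

**Differentiating naringenin.** Flavanone 4 goes back through mesylate 3 and sakuranetin 2 to 1. The three hydroxyls are told apart by acidity and chelation: methyl on the most acidic 7-OH, mesyl on the free 4'-OH, triflyl on the chelated 5-OH.

**Primed unit, C3' aryl.** Iodide 30 comes from bromide 29 by halogen exchange. Bromide 29 is cut at C3'–aryl into redox-active ester 27 and 1-iodo-3,5-dimethoxybenzene 28, the same reaction type as the fragment union. The bromide is carried as a latent iodide because it is inert to zerovalent nickel at room temperature while an aryl iodide is present.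

**Primed unit, ring contraction.** Ester 27 comes from acid 26 and ester 25, and 25 from (2R)-flavanone 22 by the same ring contraction in the mirror-image series. Ring B needs a methoxy group at C5 and bromine at C7 of the flavanone.

**Primed unit, C2' stereocentre.** No natural (2R)-flavanone of this pattern exists, so 22 is cut at C2–aryl into chromone 19 and arylboronate 21 (from phenol 20), to be joined by an asymmetric 1,4-addition. Chromone 19 comes from hydroxyacetophenone 17, and 17 through dimethoxy ketone 16 from commercial difluoro ketone 15.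

## Roads not taken

**Alternative 1:** The cut goes through ring B itself, at C4'–C3a' and C7'–C7a'. A Danheiser benzannulation would heat cyclobutenone A2, whose 3-substituent is the complete unprimed dihydrobenzofuran attached through C3, with siloxyalkyne A3, which carries C3' and C2' with their aryl groups. The pericyclic cascade would deliver ring B as resorcinol monosilyl ether A1 with the C4' hydroxyl free.
- Merits: the meta relationship between C3 and the two ring B oxygens is written into the reaction, no sp3–sp2 coupling of two large fragments is needed, and the two ring B oxygens come out differentiated.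
- Weak points: A2 and A3 between them hold all four stereocentres, so each needs its own enantioselective synthesis first. A2 has a C3–H that is benzylic and vinylogously alpha to the ketone, next to a phenoxide leaving group. A3 is an ynol silyl ether with an acyclic stereodiad. Both are fragile at benzannulation temperatures. Afterwards the primed furan must still be closed at C2' with stereocontrol and the C4 bromide turned into the styryl group.
- Comparison: in regiochemical certainty of the C3–ring B connection this road is better than the chosen one, whose radical arylation in step 18 is its least secure step. The chosen plan sets against this a chiral-pool source for C2, fragments made by precedented reactions, and a key step that takes a ring with its substituents from a natural product.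

**Alternative 2:** Ring A and the unprimed furan ring are cut together, at C3a–C7a, C4–C5 and C6–C7. [Rh(cod)2]BF4 with BINAP would join 1,6-diyne A5 (an ethynyl ether on O1, a styryl-substituted alkyne on C3) with ethoxyethyne A6 in a (2+2+2) cycloaddition. The product A4 is the target as its hexamethyl ether with an ethyl ether at C6.
- Merits: three C–C bonds and two rings in one late step, the styryl group in place from the start, and a single global dealkylation at the end. In bonds per step and convergence this is the most economical of the four plans and better than the chosen one.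
- Weak points: A5 must hold C2 and C3 in the correct relationship on an open chain, with no ring to relay the preference, next to the complete primed unit. No new stereocentre arises in the key step, so the chiral ligand decides nothing. A secondary benzylic ethynyl ether is thermally and hydrolytically labile. A6 can insert in two orientations (ethoxy at C6 or C5), and the enyne can take part itself.
- Comparison: the chosen plan is longer, but the ring does the stereochemical work (C2 from 1, C3 by trans delivery in a ring), and the oxygenation pattern is fixed by the starting material and not by the regioselectivity of an insertion.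

**Alternative 3:** The cut is at the two benzylic C–O bonds, O1–C2 and O1'–C2'. Acid would ionise both carbinols of open-chain triphenol diol A8 to 4-methoxybenzyl cations. The C7a hydroxyl and one of the two equivalent ring B hydroxyls would capture them and give A7, the C4 bromide of the skeleton.
- Merits: the carbinol configurations do not matter, since each ring closes to the trans isomer under control of C3 or C3', so only two stereocentres need absolute control. Both furan rings form at once, and ring B is locally symmetric. In these respects it is at least as good as the chosen plan, and it uses the same thermodynamic bias that keeps C2 and C2' trans in step 20.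
- Weak points: the burden moves to C3 and C3', two acyclic di- and triarylmethine centres with no reliable catalytic asymmetric entry. Each cation sits next to such a methine and can lose the adjacent proton to give a stilbene, or be trapped by an electron-rich ring carbon instead of oxygen. The styryl group must still be added afterwards.
- Comparison: the chosen plan takes C2 from the chiral pool and lets it set C3 in a ring, and it meets C2' with a precedented asymmetric addition. It gives up the one-step formation of both rings.

Key step: step 4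

Assumption: commercial (2S)-naringenin is taken to be of high enantiomeric purity (batches differ, so this is verified by chiral HPLC before use), and flavanone C2 is taken to be configurationally stable as long as strong base, heat and a free 4'-phenoxide are not combined.

## Route

Step 1
Reactants: 1 (2S)-naringenin
Product: 2 (2S)-sakuranetin [(2S)-5-hydroxy-2-(4-hydroxyphenyl)-7-methoxychroman-4-one]
Conditions: MeOH (1.1 equiv), PPh3, DIAD, THF, 0 °C to rt
Reagents that add atoms: methanol, CO
Why: Mitsunobu etherification takes the most acidic phenol, the 7-OH para to the carbonyl group; the chelated 5-OH and the less acidic 4'-OH react more slowly, and the near-neutral medium avoids base-induced ring opening to the chalcone, which would racemise C2.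

Step 2
Reactants: 2 (2S)-sakuranetin
Product: 3 4-[(2S)-5-hydroxy-7-methoxy-4-oxochroman-2-yl]phenyl methanesulfonate
Conditions: MsCl (1.05 equiv), Et3N, CH2Cl2, −20 °C
Reagents that add atoms: methanesulfonyl chloride, CS(Cl)(=O)=O
Why: Sulfonylation of the only free, unchelated phenol; the 5-OH is held in a hydrogen bond to the ketone and stays untouched at low temperature.

Step 3
Reactants: 3 4-[(2S)-5-hydroxy-7-methoxy-4-oxochroman-2-yl]phenyl methanesulfonate
Product: 4 4-[(2S)-7-methoxy-4-oxo-5-(trifluoromethanesulfonyloxy)chroman-2-yl]phenyl methanesulfonate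
Conditions: Tf2O, pyridine, CH2Cl2, 0 °C
Reagents that add atoms: trifluoromethanesulfonic anhydride, O=S(=O)(OS(=O)(=O)C(F)(F)F)C(F)(F)F
Why: Triflation of a chelated 5-hydroxyl of a flavonoid needs the strongest sulfonylating agent and is a standard way to prepare C5 for cross-coupling; the triflate also removes the phenol that trivalent iodine would oxidise.

Step 4
Reactants: 4 4-[(2S)-7-methoxy-4-oxo-5-(trifluoromethanesulfonyloxy)chroman-2-yl]phenyl methanesulfonate; 5 (diacetoxyiodo)benzene; 6 trimethyl orthoformate
Product: 9 methyl (2S,3S)-6-methoxy-2-[4-(methanesulfonyloxy)phenyl]-4-(trifluoromethanesulfonyloxy)-2,3-dihydro-1-benzofuran-3-carboxylate, via methyl enol ether 7 (not isolated), via iodanyl dimethyl ketal 8 (not isolated)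
Conditions: PhI(OAc)2 (1.2 equiv), conc. H2SO4, HC(OMe)3 (solvent), rt
Reagents that add atoms: trimethyl orthoformate (6), COC(OC)OC
Why: Acid and orthoformate turn ketone 4 into methyl enol ether 7, which the trivalent iodine electrophile attacks at C3 on the face away from the C2 aryl group to give ketal 8 (drawn with acetate as the remaining ligand on iodine). With the C4–C4a bond antiperiplanar to the C3–I bond, the ring A carbon C4a shifts from C4 to C3 as iodobenzene leaves, forming C3–C3a with inversion at C3, and the dimethoxycarbenium ion left at the old carbonyl carbon loses a methyl group to give the ester. The closest known reaction type is the oxidative ring contraction of flavanones to methyl trans-2-aryl-2,3-dihydrobenzofuran-3-carboxylates by PhI(OAc)2 or Tl(NO3)3 in trimethyl orthoformate, a cyclic case of the 1,2-aryl shift of aryl ketones to arylacetates. The five-membered ring arises not by cyclisation but by contraction of the six-membered ring through a bridged phenonium-type transition state, that is a 3-exo-tet attack of the ring A ipso carbon on C3. C2 is untouched and stays S; C3 is set by C2, because anti iodination followed by invertive migration puts the ester trans to the aryl group, which is also the thermodynamic arrangement reachable by enolisation. The step needs ring A to migrate in preference to the C2 aryl group (isoflavone pathway) and to proton loss (flavone pathway): the para methoxy group and the ortho ring oxygen make C4a a good migrating carbon despite the ortho triflate, and the mesylate makes the C2 aryl group a poor one and shields that ring from the oxidant.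

Step 5
Reactants: 9 methyl (2S,3S)-6-methoxy-2-[4-(methanesulfonyloxy)phenyl]-4-(trifluoromethanesulfonyloxy)-2,3-dihydro-1-benzofuran-3-carboxylate; 10 (E)-2-[2-(4-methoxyphenyl)ethenyl]-4,4,5,5-tetramethyl-1,3,2-dioxaborolane
Product: 11 methyl (2S,3S)-6-methoxy-4-[(E)-2-(4-methoxyphenyl)ethenyl]-2-[4-(methanesulfonyloxy)phenyl]-2,3-dihydro-1-benzofuran-3-carboxylate
Conditions: Pd(dppf)Cl2 (5 mol%), K3PO4, 1,4-dioxane/H2O, 80 °C
Reagents that add atoms: boronate 10, COc1ccc(/C=C/B2OC(C)(C)C(C)(C)O2)cc1
Why: Suzuki–Miyaura coupling of an aryl triflate with an alkenylboronate, with retention of the E geometry; zerovalent palladium with this ligand inserts into the triflate and leaves the aryl mesylate alone, and any enolisation at C3 can only return the trans ester.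

Step 6
Reactants: 11 methyl (2S,3S)-6-methoxy-4-[(E)-2-(4-methoxyphenyl)ethenyl]-2-[4-(methanesulfonyloxy)phenyl]-2,3-dihydro-1-benzofuran-3-carboxylate
Product: 12 (2S,3S)-6-methoxy-4-[(E)-2-(4-methoxyphenyl)ethenyl]-2-[4-(methanesulfonyloxy)phenyl]-2,3-dihydro-1-benzofuran-3-carboxylic acid
Conditions: LiOH·H2O, THF/MeOH/H2O, 0 °C to rt; then 1 M HCl
Reagents that add atoms: lithium hydroxide, [Li+].[OH-]
Why: Ester saponification; aryl mesylates survive cold LiOH, and loss of the C2 phenoxide from the C3 enolate would be the reverse of a 5-endo-trig closure, so C2 keeps its configuration.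

Step 7
Reactants: 12 (2S,3S)-6-methoxy-4-[(E)-2-(4-methoxyphenyl)ethenyl]-2-[4-(methanesulfonyloxy)phenyl]-2,3-dihydro-1-benzofuran-3-carboxylic acid; 13 N-hydroxyphthalimide
Product: 14 1,3-dioxoisoindolin-2-yl (2S,3S)-6-methoxy-4-[(E)-2-(4-methoxyphenyl)ethenyl]-2-[4-(methanesulfonyloxy)phenyl]-2,3-dihydro-1-benzofuran-3-carboxylate
Conditions: N-hydroxyphthalimide, DIC, DMAP (cat.), CH2Cl2, rt
Reagents that add atoms: N-hydroxyphthalimide (13), O=C1c2ccccc2C(=O)N1O
Why: Carbodiimide esterification to the redox-active ester; no other nucleophilic group is free.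

Step 8
Reactants: 15 1-(4-bromo-2,6-difluorophenyl)ethan-1-one
Product: 16 1-(4-bromo-2,6-dimethoxyphenyl)ethan-1-one
Conditions: NaOMe (3 equiv), MeOH/DMF, 80 °C
Reagents that add atoms: sodium methoxide, C[O-].[Na+]
Why: Twofold nucleophilic aromatic substitution; both fluorides are ortho to the acetyl group and fluoride is by far the better leaving group, so the bromide stays, and the first methoxy group is meta to the second fluoride and does not deactivate it.

Step 9
Reactants: 16 1-(4-bromo-2,6-dimethoxyphenyl)ethan-1-one
Product: 17 1-(4-bromo-2-hydroxy-6-methoxyphenyl)ethan-1-one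
Conditions: BCl3 (1.1 equiv), CH2Cl2, −78 to 0 °C
Reagents that add atoms: none
Why: Chelation-controlled mono-demethylation ortho to a ketone; the boron chelate formed after the first cleavage protects the second methyl ether.

Step 10
Reactants: 17 1-(4-bromo-2-hydroxy-6-methoxyphenyl)ethan-1-one
Product: 19 7-bromo-5-methoxy-4H-chromen-4-one, via enaminone 18 (not isolated)
Conditions: Me2NCH(OMe)2, toluene, 100 °C; then conc. HCl, CH2Cl2, 40 °C
Reagents that add atoms: N,N-dimethylformamide dimethyl acetal, COC(OC)N(C)C
Why: Standard chromone synthesis: condensation at the methyl ketone gives enaminone 18, and acid makes the phenol add to it with loss of dimethylamine.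

Step 11
Reactants: 20 4-(4,4,5,5-tetramethyl-1,3,2-dioxaborolan-2-yl)phenol
Product: 21 4-(4,4,5,5-tetramethyl-1,3,2-dioxaborolan-2-yl)phenyl methanesulfonate
Conditions: MsCl, Et3N, CH2Cl2, 0 °C
Reagents that add atoms: methanesulfonyl chloride, CS(Cl)(=O)=O
Why: Simple phenol sulfonylation; it gives the aryl donor already in the electron-poor form that the ring contraction of step 13 requires.

Step 12
Reactants: 19 7-bromo-5-methoxy-4H-chromen-4-one; 21 4-(4,4,5,5-tetramethyl-1,3,2-dioxaborolan-2-yl)phenyl methanesulfonate
Product: 22 4-[(2R)-7-bromo-5-methoxy-4-oxochroman-2-yl]phenyl methanesulfonate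
Conditions: [Rh(OH)(cod)]2 (3 mol%), MeO-F12-BIPHEP (antipode that gives 2R), toluene/H2O, 40 °C
Reagents that add atoms: boronate 21, CS(=O)(=O)Oc1ccc(B2OC(C)(C)C(C)(C)O2)cc1
Why: Hayashi–Miyaura asymmetric 1,4-addition of an arylboron reagent to a chromone, a known entry to flavanones of high ee; the chiral bisphosphine on rhodium sets C2 (R, to be confirmed by the sign of the CD spectrum against the 2S series), the aryl bromide is inert to monovalent rhodium, and the electron-poor ligand suppresses a second addition to the product ketone.

Step 13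
Reactants: 22 4-[(2R)-7-bromo-5-methoxy-4-oxochroman-2-yl]phenyl methanesulfonate; 5 (diacetoxyiodo)benzene; 6 trimethyl orthoformate
Product: 25 methyl (2R,3R)-6-bromo-4-methoxy-2-[4-(methanesulfonyloxy)phenyl]-2,3-dihydro-1-benzofuran-3-carboxylate, via methyl enol ether 23 (not isolated), via iodanyl dimethyl ketal 24 (not isolated)
Conditions: PhI(OAc)2 (1.2 equiv), conc. H2SO4, HC(OMe)3 (solvent), rt
Reagents that add atoms: trimethyl orthoformate (6), COC(OC)OC
Why: The oxidative flavanone ring contraction of step 4 in the enantiomeric series: through 23 and 24 the ring carbon C4a, flanked by a methoxy group and the ring oxygen, migrates to C3 and the ester ends trans to the mesyloxyphenyl group (2R,3R). The aryl bromide is inert to trivalent iodine.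

Step 14
Reactants: 25 methyl (2R,3R)-6-bromo-4-methoxy-2-[4-(methanesulfonyloxy)phenyl]-2,3-dihydro-1-benzofuran-3-carboxylate
Product: 26 (2R,3R)-6-bromo-4-methoxy-2-[4-(methanesulfonyloxy)phenyl]-2,3-dihydro-1-benzofuran-3-carboxylic acid
Conditions: LiOH·H2O, THF/MeOH/H2O, 0 °C to rt; then 1 M HCl
Reagents that add atoms: lithium hydroxide, [Li+].[OH-]
Why: Ester saponification as in step 6; mesylate and bromide are stable and C2 is not affected.

Step 15
Reactants: 26 (2R,3R)-6-bromo-4-methoxy-2-[4-(methanesulfonyloxy)phenyl]-2,3-dihydro-1-benzofuran-3-carboxylic acid; 13 N-hydroxyphthalimide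
Product: 27 1,3-dioxoisoindolin-2-yl (2R,3R)-6-bromo-4-methoxy-2-[4-(methanesulfonyloxy)phenyl]-2,3-dihydro-1-benzofuran-3-carboxylate
Conditions: N-hydroxyphthalimide, DIC, DMAP (cat.), CH2Cl2, rt
Reagents that add atoms: N-hydroxyphthalimide (13), O=C1c2ccccc2C(=O)N1O
Why: Carbodiimide esterification to the redox-active ester, as in step 7.

Step 16
Reactants: 27 1,3-dioxoisoindolin-2-yl (2R,3R)-6-bromo-4-methoxy-2-[4-(methanesulfonyloxy)phenyl]-2,3-dihydro-1-benzofuran-3-carboxylate; 28 1-iodo-3,5-dimethoxybenzene
Product: 29 4-[(2R,3R)-6-bromo-3-(3,5-dimethoxyphenyl)-4-methoxy-2,3-dihydro-1-benzofuran-2-yl]phenyl methanesulfonate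
Conditions: 28 (3 equiv), NiBr2(dme) (10 mol%), dtbbpy (10 mol%), Zn, DMA, rt
Reagents that add atoms: 1-iodo-3,5-dimethoxybenzene (28), COc1cc(I)cc(OC)c1
Why: Nickel-catalysed decarboxylative cross-electrophile coupling of an N-hydroxyphthalimide ester with an aryl iodide: reduction releases CO2 and the C3' radical, which the arylnickel species captures on the face away from the C2' aryl group, so the new aryl group ends trans (3'R). Zerovalent nickel inserts into the aryl iodide, used in excess, much faster than into the C6' bromide at room temperature.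

Step 17
Reactants: 29 4-[(2R,3R)-6-bromo-3-(3,5-dimethoxyphenyl)-4-methoxy-2,3-dihydro-1-benzofuran-2-yl]phenyl methanesulfonate
Product: 30 4-[(2R,3R)-3-(3,5-dimethoxyphenyl)-6-iodo-4-methoxy-2,3-dihydro-1-benzofuran-2-yl]phenyl methanesulfonate
Conditions: CuI (10 mol%), trans-N,N'-dimethylcyclohexane-1,2-diamine, NaI, 1,4-dioxane, 110 °C
Reagents that add atoms: sodium iodide, [Na+].[I-]
Why: Copper-catalysed aromatic Finkelstein reaction; it turns the bromide that was inert in step 16 into the iodide that the fragment union needs, without touching the mesylate or the stereocentres.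

Step 18
Reactants: 14 1,3-dioxoisoindolin-2-yl (2S,3S)-6-methoxy-4-[(E)-2-(4-methoxyphenyl)ethenyl]-2-[4-(methanesulfonyloxy)phenyl]-2,3-dihydro-1-benzofuran-3-carboxylate; 30 4-[(2R,3R)-3-(3,5-dimethoxyphenyl)-6-iodo-4-methoxy-2,3-dihydro-1-benzofuran-2-yl]phenyl methanesulfonate
Product: 31 (2S,3S)-3-[(2R,3R)-3-(3,5-dimethoxyphenyl)-4-methoxy-2-(4-mesyloxyphenyl)-2,3-dihydrobenzofuran-6-yl]-6-methoxy-4-[(E)-4-methoxystyryl]-2-(4-mesyloxyphenyl)-2,3-dihydrobenzofuran
Conditions: 14 (1.5 equiv), NiBr2(dme) (20 mol%), dtbbpy (20 mol%), Zn, DMA, rt, dark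
Reagents that add atoms: aryl iodide 30, COc1cc(I)cc2c1[C@@H](c1cc(OC)cc(OC)c1)[C@H](c1ccc(OS(C)(=O)=O)cc1)O2
Why: The same decarboxylative cross-electrophile coupling joins the two units: the C3 radical from 14 is captured by the arylnickel species made from 30 anti to the C2 aryl group, which sets C3 (S, trans). Aryl mesylates and the stilbene are inert to zerovalent nickel with a bipyridine ligand at room temperature, and the radical cannot cyclise onto the styryl group without forming a four-membered ring or closing 5-endo.

Step 19
Reactants: 31 (2S,3S)-3-[(2R,3R)-3-(3,5-dimethoxyphenyl)-4-methoxy-2-(4-mesyloxyphenyl)-2,3-dihydrobenzofuran-6-yl]-6-methoxy-4-[(E)-4-methoxystyryl]-2-(4-mesyloxyphenyl)-2,3-dihydrobenzofuran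
Product: 32 (2S,3S)-3-[(2R,3R)-3-(3,5-dimethoxyphenyl)-2-(4-hydroxyphenyl)-4-methoxy-2,3-dihydrobenzofuran-6-yl]-2-(4-hydroxyphenyl)-6-methoxy-4-[(E)-4-methoxystyryl]-2,3-dihydrobenzofuran
Conditions: LiN(iPr)2 (2.5 equiv), THF, −78 °C; then aq. NH4Cl
Reagents that add atoms: none
Why: Aryl mesylate cleavage by amide base (E1cB loss of sulfene) at low temperature; no hot base is used, so the liberated 4-phenoxides cannot open the furan rings through quinone methides, and the methyl ethers are untouched.

Step 20
Reactants: 32 (2S,3S)-3-[(2R,3R)-3-(3,5-dimethoxyphenyl)-2-(4-hydroxyphenyl)-4-methoxy-2,3-dihydrobenzofuran-6-yl]-2-(4-hydroxyphenyl)-6-methoxy-4-[(E)-4-methoxystyryl]-2,3-dihydrobenzofuran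
Product: 33 (2S,3S)-3-[(2R,3R)-3-(3,5-dihydroxyphenyl)-4-hydroxy-2-(4-hydroxyphenyl)-2,3-dihydrobenzofuran-6-yl]-2-(4-hydroxyphenyl)-4-[(E)-4-hydroxystyryl]-2,3-dihydrobenzofuran-6-ol (CNP0188679.4)
Conditions: BBr3 (excess), CH2Cl2, −78 °C to rt, dark; then MeOH
Reagents that add atoms: none
Why: Global cleavage of the five aryl methyl ethers with BBr3, the usual last step for oligostilbenes; C3 and C3' cannot epimerise, so a C2–O or C2'–O bond that ionises and recloses returns to the trans arrangement.

## Compound list

1 | (2S)-naringenin [(2S)-5,7-dihydroxy-2-(4-hydroxyphenyl)chroman-4-one] | O=C1C[C@@H](c2ccc(O)cc2)Oc2cc(O)cc(O)c12 | starting material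
2 | (2S)-sakuranetin [(2S)-5-hydroxy-2-(4-hydroxyphenyl)-7-methoxychroman-4-one] | O=C1C[C@@H](c2ccc(O)cc2)Oc2cc(OC)cc(O)c12 | intermediate
3 | 4-[(2S)-5-hydroxy-7-methoxy-4-oxochroman-2-yl]phenyl methanesulfonate | O=C1C[C@@H](c2ccc(OS(C)(=O)=O)cc2)Oc2cc(OC)cc(O)c12 | intermediate
4 | 4-[(2S)-7-methoxy-4-oxo-5-(trifluoromethanesulfonyloxy)chroman-2-yl]phenyl methanesulfonate | O=C1C[C@@H](c2ccc(OS(C)(=O)=O)cc2)Oc2cc(OC)cc(OS(=O)(=O)C(F)(F)F)c12 | intermediate
5 | (diacetoxyiodo)benzene, PhI(OAc)2 | CC(=O)OI(OC(C)=O)c1ccccc1 | starting material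
6 | trimethyl orthoformate | COC(OC)OC | starting material
7 | 4-[(2S)-4,7-dimethoxy-5-(trifluoromethanesulfonyloxy)-2H-chromen-2-yl]phenyl methanesulfonate (methyl enol ether of 4) | COC1=C[C@@H](c2ccc(OS(C)(=O)=O)cc2)Oc2cc(OC)cc(OS(=O)(=O)C(F)(F)F)c12 | intermediate
8 | 4-[(2R,3R)-3-[acetoxy(phenyl)iodanyl]-4,4,7-trimethoxy-5-(trifluoromethanesulfonyloxy)chroman-2-yl]phenyl methanesulfonate (iodine trans to the aryl group; C2 arranged in space as in 4) | COC1(OC)[C@H](I(OC(C)=O)c2ccccc2)[C@@H](c2ccc(OS(C)(=O)=O)cc2)Oc2cc(OC)cc(OS(=O)(=O)C(F)(F)F)c12 | intermediate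
9 | methyl (2S,3S)-6-methoxy-2-[4-(methanesulfonyloxy)phenyl]-4-(trifluoromethanesulfonyloxy)-2,3-dihydro-1-benzofuran-3-carboxylate (trans) | FC(F)(F)S(=O)(=O)Oc1cc(OC)cc2c1[C@H](C(=O)OC)[C@@H](c1ccc(OS(C)(=O)=O)cc1)O2 | intermediate
10 | (E)-2-[2-(4-methoxyphenyl)ethenyl]-4,4,5,5-tetramethyl-1,3,2-dioxaborolane | COc1ccc(/C=C/B2OC(C)(C)C(C)(C)O2)cc1 | starting material
11 | methyl (2S,3S)-6-methoxy-4-[(E)-2-(4-methoxyphenyl)ethenyl]-2-[4-(methanesulfonyloxy)phenyl]-2,3-dihydro-1-benzofuran-3-carboxylate (trans) | COc1ccc(/C=C/c2cc(OC)cc3c2[C@H](C(=O)OC)[C@@H](c2ccc(OS(C)(=O)=O)cc2)O3)cc1 | intermediate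
12 | (2S,3S)-6-methoxy-4-[(E)-2-(4-methoxyphenyl)ethenyl]-2-[4-(methanesulfonyloxy)phenyl]-2,3-dihydro-1-benzofuran-3-carboxylic acid (trans) | COc1ccc(/C=C/c2cc(OC)cc3c2[C@H](C(O)=O)[C@@H](c2ccc(OS(C)(=O)=O)cc2)O3)cc1 | intermediate
13 | N-hydroxyphthalimide | O=C1c2ccccc2C(=O)N1O | starting material
14 | 1,3-dioxoisoindolin-2-yl (2S,3S)-6-methoxy-4-[(E)-2-(4-methoxyphenyl)ethenyl]-2-[4-(methanesulfonyloxy)phenyl]-2,3-dihydro-1-benzofuran-3-carboxylate (trans) | COc1ccc(/C=C/c2cc(OC)cc3c2[C@H](C(=O)ON2C(=O)c4ccccc4C2=O)[C@@H](c2ccc(OS(C)(=O)=O)cc2)O3)cc1 | intermediate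
15 | 1-(4-bromo-2,6-difluorophenyl)ethan-1-one | CC(=O)c1c(F)cc(Br)cc1F | starting material
16 | 1-(4-bromo-2,6-dimethoxyphenyl)ethan-1-one | CC(=O)c1c(OC)cc(Br)cc1OC | intermediate
17 | 1-(4-bromo-2-hydroxy-6-methoxyphenyl)ethan-1-one | CC(=O)c1c(O)cc(Br)cc1OC | intermediate
18 | (E)-1-(4-bromo-2-hydroxy-6-methoxyphenyl)-3-(dimethylamino)prop-2-en-1-one | CN(C)/C=C/C(=O)c1c(O)cc(Br)cc1OC | intermediate
19 | 7-bromo-5-methoxy-4H-chromen-4-one | O=c1ccoc2cc(Br)cc(OC)c12 | intermediate
20 | 4-(4,4,5,5-tetramethyl-1,3,2-dioxaborolan-2-yl)phenol | Oc1ccc(B2OC(C)(C)C(C)(C)O2)cc1 | starting material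
21 | 4-(4,4,5,5-tetramethyl-1,3,2-dioxaborolan-2-yl)phenyl methanesulfonate | CS(=O)(=O)Oc1ccc(B2OC(C)(C)C(C)(C)O2)cc1 | intermediate
22 | 4-[(2R)-7-bromo-5-methoxy-4-oxochroman-2-yl]phenyl methanesulfonate | O=C1C[C@H](c2ccc(OS(C)(=O)=O)cc2)Oc2cc(Br)cc(OC)c12 | intermediate
23 | 4-[(2R)-7-bromo-4,5-dimethoxy-2H-chromen-2-yl]phenyl methanesulfonate (methyl enol ether of 22) | COC1=C[C@H](c2ccc(OS(C)(=O)=O)cc2)Oc2cc(Br)cc(OC)c12 | intermediate
24 | 4-[(2S,3S)-3-[acetoxy(phenyl)iodanyl]-7-bromo-4,4,5-trimethoxychroman-2-yl]phenyl methanesulfonate (iodine trans to the aryl group; C2 arranged in space as in 22) | COC1(OC)[C@@H](I(OC(C)=O)c2ccccc2)[C@H](c2ccc(OS(C)(=O)=O)cc2)Oc2cc(Br)cc(OC)c12 | intermediate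
25 | methyl (2R,3R)-6-bromo-4-methoxy-2-[4-(methanesulfonyloxy)phenyl]-2,3-dihydro-1-benzofuran-3-carboxylate (trans) | COc1cc(Br)cc2c1[C@@H](C(=O)OC)[C@H](c1ccc(OS(C)(=O)=O)cc1)O2 | intermediate
26 | (2R,3R)-6-bromo-4-methoxy-2-[4-(methanesulfonyloxy)phenyl]-2,3-dihydro-1-benzofuran-3-carboxylic acid (trans) | COc1cc(Br)cc2c1[C@@H](C(O)=O)[C@H](c1ccc(OS(C)(=O)=O)cc1)O2 | intermediate
27 | 1,3-dioxoisoindolin-2-yl (2R,3R)-6-bromo-4-methoxy-2-[4-(methanesulfonyloxy)phenyl]-2,3-dihydro-1-benzofuran-3-carboxylate (trans) | COc1cc(Br)cc2c1[C@@H](C(=O)ON1C(=O)c3ccccc3C1=O)[C@H](c1ccc(OS(C)(=O)=O)cc1)O2 | intermediate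
28 | 1-iodo-3,5-dimethoxybenzene | COc1cc(I)cc(OC)c1 | starting material
29 | 4-[(2R,3R)-6-bromo-3-(3,5-dimethoxyphenyl)-4-methoxy-2,3-dihydro-1-benzofuran-2-yl]phenyl methanesulfonate (trans) | COc1cc(Br)cc2c1[C@@H](c1cc(OC)cc(OC)c1)[C@H](c1ccc(OS(C)(=O)=O)cc1)O2 | intermediate
30 | 4-[(2R,3R)-3-(3,5-dimethoxyphenyl)-6-iodo-4-methoxy-2,3-dihydro-1-benzofuran-2-yl]phenyl methanesulfonate (trans) | COc1cc(I)cc2c1[C@@H](c1cc(OC)cc(OC)c1)[C@H](c1ccc(OS(C)(=O)=O)cc1)O2 | intermediate
31 | (2S,3S)-3-[(2R,3R)-3-(3,5-dimethoxyphenyl)-4-methoxy-2-(4-mesyloxyphenyl)-2,3-dihydrobenzofuran-6-yl]-6-methoxy-4-[(E)-4-methoxystyryl]-2-(4-mesyloxyphenyl)-2,3-dihydrobenzofuran (both rings trans) | COc1ccc(/C=C/c2cc(OC)cc3c2[C@H](c2cc(OC)c4c(c2)O[C@@H](c2ccc(OS(C)(=O)=O)cc2)[C@@H]4c2cc(OC)cc(OC)c2)[C@@H](c2ccc(OS(C)(=O)=O)cc2)O3)cc1 | intermediate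
32 | (2S,3S)-3-[(2R,3R)-3-(3,5-dimethoxyphenyl)-2-(4-hydroxyphenyl)-4-methoxy-2,3-dihydrobenzofuran-6-yl]-2-(4-hydroxyphenyl)-6-methoxy-4-[(E)-4-methoxystyryl]-2,3-dihydrobenzofuran | COc1ccc(/C=C/c2cc(OC)cc3c2[C@H](c2cc(OC)c4c(c2)O[C@@H](c2ccc(O)cc2)[C@@H]4c2cc(OC)cc(OC)c2)[C@@H](c2ccc(O)cc2)O3)cc1 | intermediate
33 | (2S,3S)-3-[(2R,3R)-3-(3,5-dihydroxyphenyl)-4-hydroxy-2-(4-hydroxyphenyl)-2,3-dihydrobenzofuran-6-yl]-2-(4-hydroxyphenyl)-4-[(E)-4-hydroxystyryl]-2,3-dihydrobenzofuran-6-ol (CNP0188679.4) | Oc1ccc(/C=C/c2cc(O)cc3c2[C@H](c2cc(O)c4c(c2)O[C@@H](c2ccc(O)cc2)[C@@H]4c2cc(O)cc(O)c2)[C@@H](c2ccc(O)cc2)O3)cc1 | target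

## Step count and least certain steps

Total: 20 steps. Longest linear sequence: 12 steps, from 15 to 33 through steps 8, 9, 10 and 12 to 20. The branch from 1 is 10 steps (steps 1 to 7 and 18 to 20), and step 11 is a one-step side branch.

**Step 4 (key step).** The most likely failure is a slow or misdirected 1,2-shift. The ortho triflate lowers the migratory aptitude of ring A, so the iodine-bearing C3 may instead lose the C2 proton (dehydrogenation to the flavone) or be displaced by methanol (alpha-methoxylation). Enol ether formation next to the peri triflate may also be incomplete. Step 13 runs the same reaction, but on a ring without a sulfonate, and is less exposed. Fallback: a Wolff ring contraction, which forms the same C3–C3a bond by shifting the same ring A carbon but gives it no competitor. It sets out from 4. Trifluoroacetylation at C3 (LiN(SiMe3)2, CF3CO2CH2CF3, THF, −78 °C) gives the 3-trifluoroacetyl ketone F1. Deacylative diazo transfer (MsN3, Et3N, MeCN) gives the 3-diazo ketone F2. Irradiation in methanol gives the ketene F3, which is trapped as the methyl ester. Equilibration with DBU then gives the trans ester, and the sequence comes back to the route at 9.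

**Step 18 (fragment union).** The stabilised and hindered benzylic C3 radical may dimerise or be reduced (protodecarboxylation) faster than the arylnickel species captures it, and the two valuable partners cannot be used in large excess. Fallback: a decarboxylative Negishi-type coupling in which the aryl group comes as a nucleophile, so the arylnickel species is present before the radical is formed. It sets out from 30. Iodine–magnesium exchange (iPrMgCl·LiCl, THF, −20 °C) and transmetalation with ZnCl2 give the arylzinc chloride F4, which is coupled with 14 under NiCl2(glyme)/dtbbpy in THF/DMF. It comes back to the route at 31.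

**Step 16.** Chemoselectivity between the two halides may be lost: oxidative addition of zerovalent nickel into the C6' bromide of 27 or 29 would lead to oligomerisation or hydrodebromination. Fallback: an iron-catalysed, redox-neutral arylation in which no low-valent species that inserts into aryl bromides is present. It sets out from 27, which is treated with bis(3,5-dimethoxyphenyl)zinc F5 (from commercial 3,5-dimethoxyphenylmagnesium chloride and ZnCl2), Fe(acac)3 and 1,2-bis(diphenylphosphino)benzene in THF. It comes back to the route at 29.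

**Step 12.** Enantiomeric purity may erode through reversible ring opening of the flavanone enolate (retro-oxa-Michael) in the basic aqueous phase, and turnover may be slow next to the peri methoxy group. Fallback: racemic addition followed by kinetic resolution. It sets out from 19 and 21. The same addition with [Rh(OH)(cod)]2 and no chiral ligand gives the racemic flavanone F6. Noyori–Ikariya transfer hydrogenation (RuCl(p-cymene)(TsDPEN), HCO2H/Et3N), with the catalyst enantiomer that reduces the 2S ketone, converts that half into the cis-flavan-4-ol F7, which is separated. The unreduced ketone is 22, where the route is rejoined.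

**Step 20.** Acid may trigger skeletal change: ionisation of a C2–O or C2'–O bond para to a free hydroxyl, or protonation of the stilbene, followed by capture of the cation by an electron-rich ring (seven-membered ring formation) or alkene isomerisation. Fallback: reverse the order of the last two operations, so that both mesylates keep the C2 and C2' aryl groups electron-poor while the Lewis acid is present. It sets out from 31. BBr3 (CH2Cl2, −78 °C to rt) gives the pentaphenol bis-mesylate F8, and LiN(iPr)2 in excess (THF, −78 °C, argon) then removes the two mesylates. It comes back to the route at 33.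

## Further compounds

F1 | step 4 | 4-[(2S)-7-methoxy-4-oxo-3-(trifluoroacetyl)-5-(trifluoromethanesulfonyloxy)chroman-2-yl]phenyl methanesulfonate (C3 epimers and enol form) | O=C1C(C(=O)C(F)(F)F)[C@@H](c2ccc(OS(C)(=O)=O)cc2)Oc2cc(OC)cc(OS(=O)(=O)C(F)(F)F)c12
F2 | step 4 | 4-[(2R)-3-diazo-7-methoxy-4-oxo-5-(trifluoromethanesulfonyloxy)chroman-2-yl]phenyl methanesulfonate (C2 arranged in space as in 4) | O=C1C(=[N+]=[N-])[C@@H](c2ccc(OS(C)(=O)=O)cc2)Oc2cc(OC)cc(OS(=O)(=O)C(F)(F)F)c12
F3 | step 4 | 4-[(2R)-6-methoxy-3-(oxomethylidene)-4-(trifluoromethanesulfonyloxy)-2,3-dihydro-1-benzofuran-2-yl]phenyl methanesulfonate (ketene; C2 arranged in space as in 4) | O=C=C1[C@@H](c2ccc(OS(C)(=O)=O)cc2)Oc2cc(OC)cc(OS(=O)(=O)C(F)(F)F)c12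
F4 | step 18 | {(2R,3R)-3-(3,5-dimethoxyphenyl)-4-methoxy-2-[4-(methanesulfonyloxy)phenyl]-2,3-dihydro-1-benzofuran-6-yl}zinc chloride | COc1cc([Zn]Cl)cc2c1[C@@H](c1cc(OC)cc(OC)c1)[C@H](c1ccc(OS(C)(=O)=O)cc1)O2
F5 | step 16 | bis(3,5-dimethoxyphenyl)zinc | COc1cc(OC)cc([Zn]c2cc(OC)cc(OC)c2)c1
F6 | step 12 | racemic 4-(7-bromo-5-methoxy-4-oxochroman-2-yl)phenyl methanesulfonate | O=C1CC(c2ccc(OS(C)(=O)=O)cc2)Oc2cc(Br)cc(OC)c12
F7 | step 12 | 4-[(2S,4S)-7-bromo-4-hydroxy-5-methoxychroman-2-yl]phenyl methanesulfonate (2,4-cis) | O[C@H]1C[C@@H](c2ccc(OS(C)(=O)=O)cc2)Oc2cc(Br)cc(OC)c12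
F8 | step 20 | (2S,3S)-3-[(2R,3R)-3-(3,5-dihydroxyphenyl)-4-hydroxy-2-(4-mesyloxyphenyl)-2,3-dihydrobenzofuran-6-yl]-4-[(E)-4-hydroxystyryl]-2-(4-mesyloxyphenyl)-2,3-dihydrobenzofuran-6-ol | Oc1ccc(/C=C/c2cc(O)cc3c2[C@H](c2cc(O)c4c(c2)O[C@@H](c2ccc(OS(C)(=O)=O)cc2)[C@@H]4c2cc(O)cc(O)c2)[C@@H](c2ccc(OS(C)(=O)=O)cc2)O3)cc1
A1 | alternative 1 | ring B resorcinol monosilyl ether with the primed furan ring still open (C4' hydroxyl free, C7a' triisopropylsilyl ether, C2' tert-butyldimethylsilyl ether) | Brc1cc(OC)cc2c1[C@H](c1cc(O)c(c(O[Si](C(C)C)(C(C)C)C(C)C)c1)[C@@H](c1cc(OC)cc(OC)c1)[C@@H](O[Si](C)(C)C(C)(C)C)c1ccc(OC)cc1)[C@@H](c1ccc(OC)cc1)O2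
A2 | alternative 1 | 3-[trans-4-bromo-6-methoxy-2-(4-methoxyphenyl)-2,3-dihydro-1-benzofuran-3-yl]cyclobut-2-en-1-one (2S; C3 arranged as in the target) | Brc1cc(OC)cc2c1[C@H](C1=CC(=O)C1)[C@@H](c1ccc(OC)cc1)O2
A3 | alternative 1 | triisopropylsilyl ynol ether carrying C3' (3,5-dimethoxyphenyl) and C2' (tert-butyldimethylsilyloxy and 4-methoxyphenyl) | CC(C)[Si](C(C)C)(C(C)C)OC#C[C@@H](c1cc(OC)cc(OC)c1)[C@@H](O[Si](C)(C)C(C)(C)C)c1ccc(OC)cc1
A4 | alternative 2 | target as hexamethyl ether with an ethyl ether at C6 | COc1ccc(/C=C/c2cc(OCC)cc3c2[C@H](c2cc(OC)c4c(c2)O[C@@H](c2ccc(OC)cc2)[C@@H]4c2cc(OC)cc(OC)c2)[C@@H](c2ccc(OC)cc2)O3)cc1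
A5 | alternative 2 | 1,6-diyne with an ethynyl ether on O1 and a (E)-4-methoxystyryl-substituted alkyne on C3, carrying the complete primed unit | COc1ccc(/C=C/C#C[C@H](c2cc(OC)c3c(c2)O[C@@H](c2ccc(OC)cc2)[C@@H]3c2cc(OC)cc(OC)c2)[C@@H](c2ccc(OC)cc2)OC#C)cc1
A6 | alternative 2 | ethoxyethyne | CCOC#C
A7 | alternative 3 | C4 bromide of the target skeleton, pentamethyl ether with the C4' hydroxyl free | Brc1cc(OC)cc2c1[C@H](c1cc(O)c3c(c1)O[C@@H](c1ccc(OC)cc1)[C@@H]3c1cc(OC)cc(OC)c1)[C@@H](c1ccc(OC)cc1)O2
A8 | alternative 3 | open-chain triphenol diol (both carbinol centres of either configuration) | Brc1cc(OC)cc(O)c1[C@H](c1cc(O)c(c(O)c1)[C@@H](c1cc(OC)cc(OC)c1)C(O)c1ccc(OC)cc1)C(O)c1ccc(OC)cc1
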